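**Retrosynthetic overview**

1. Numbering: tridecane chain C1 (benzylic CH2) to C13 (CH3); C2 bears the acetate, C8 is the ketone. The target is unmasked by hydrogenolysis of two benzyl ethers; the acetate comes from a C2 alcohol, and that alcohol from a C2–B bond by stereoretentive oxidation.
2. Key disconnection C3–C4: a Ni-catalysed enantioselective conjunctive cross-coupling joins 1-iododecan-5-one (C4–C13) to a vinyl(benzyl)boron ate complex (C1–C3 plus the arene). In the same operation the benzyl group migrates from boron to C2 (C1–C2 bond) and the C2 stereocentre is set.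
3. Enabling feature: C2 is a secondary O-bearing carbon flanked by two CH2 groups (benzylic C1 on the 3,5-dioxygenated benzene ring, and C3), and C4 is a plain primary carbon. C2–C3 therefore maps onto a vinyl group on boron, ArCH2 onto the migrating group and the C2 oxygen onto boron; the C8 ketone, insulated by C5–C7, is carried unprotected.
4. Fragments: the iodo ketone from 5-bromopentanoyl chloride and pentylmagnesium bromide (acylation, then Finkelstein); the benzylboronate from 3,5-bis(benzyloxy)benzyl bromide (borylation).
5. Rings: none is formed; the benzene ring, the only ring of the target, is bought with both oxygens in place.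

Key step: step 4

Assumption: the absolute sense of induction of the chiral ligand in the key step is not predicted here; the ligand enantiomer that delivers the (R)-boronate is chosen after a pilot run with Mosher analysis of the derived alcohol (both ligand enantiomers are available).

**Route**

Step 1
Reactants: 1 5-bromopentanoyl chloride; 2 n-pentylmagnesium bromide
Product: 3 1-bromodecan-5-one
Conditions: Fe(acac)3 (3 mol %), THF, −78 °C, then aq. NH4Cl
Reagents that add atoms: none
Why: Iron-catalysed acylation of a Grignard reagent by an acid chloride at −78 °C should be much faster than addition to the ketone formed or attack at the primary C–Br bond, so the δ-bromo ketone should result without over-addition.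

Step 2
Reactants: 3 1-bromodecan-5-one
Product: 4 1-iododecan-5-one
Conditions: NaI (3 equiv), acetone, reflux, dark
Reagents that add atoms: sodium iodide, [Na+].[I-]
Why: Finkelstein halide exchange (SN2), driven by precipitation of NaBr, should give the primary iodide needed for fast activation by nickel.

Step 3
Reactants: 5 3,5-bis(benzyloxy)benzyl bromide
Product: 6 2-[3,5-bis(benzyloxy)benzyl]-4,4,5,5-tetramethyl-1,3,2-dioxaborolane
Conditions: B2pin2, Pd2(dba)3 (1.5 mol %), P(4-MeOC6H4)3 (6 mol %), KOAc, toluene, 50 °C
Reagents that add atoms: bis(pinacolato)diboron, CC1(C)OB(OC1(C)C)B1OC(C)(C)C(C)(C)O1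
Why: Pd-catalysed Miyaura-type borylation of a benzylic bromide should give the benzylic pinacol boronate, the aryl benzyl ethers being inert.

Step 4
Reactants: 6 2-[3,5-bis(benzyloxy)benzyl]-4,4,5,5-tetramethyl-1,3,2-dioxaborolane; 4 1-iododecan-5-one
Product: 8 (12R)-13-[3,5-bis(benzyloxy)phenyl]-12-(4,4,5,5-tetramethyl-1,3,2-dioxaborolan-2-yl)tridecan-6-one, via lithium vinylboronate complex 7 (not isolated)
Conditions: (CH2=CH)4Sn, n-BuLi, pentane, rt (vinyllithium, taken up in THF); 6 (1.05 equiv), THF, 0 °C to rt; then 4, NiBr2·glyme (5 mol %), chiral Ph-Pybox ligand (6 mol %), THF/DMSO, rt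
Reagents that add atoms: tetravinylstannane, C=C[Sn](C=C)(C=C)C=C (vinyl source, delivered as vinyllithium, C=C[Li])
Why: A ligated low-valent Ni species should abstract iodine from 4, and the resulting alkylnickel should π-bind the vinyl group of 7 and trigger anti 1,2-migration of the 3,5-bis(benzyloxy)benzyl group from boron to C2 while Ni bonds to C3; C(sp3)–C(sp3) reductive elimination then forms C3–C4, so that C1–C2, C3–C4 and the C2–B stereocentre arise in one operation. The closest known reaction type is the Ni/Pybox-catalysed enantioselective conjunctive cross-coupling of vinylboron pinacol ate complexes with unactivated primary alkyl iodides. No ring is closed. The new stereocentre C2 is controlled by the chiral ligand on nickel, which selects the enantioface of the vinyl group in the metal-induced 1,2-metalate shift; the ligand enantiomer is chosen to give (R). The step needs chemoselectivity for the conjunctive pathway over direct vinyl or benzyl transfer and over attack on the ketone: the tetracoordinate pinacol ate complex transmetalates slowly and is a poor carbonyl nucleophile, the primary iodide is activated quickly, no free organolithium remains because 6 is in slight excess, and 5-exo addition of a C4 radical to the C8 carbonyl is reversible and lies on the open-chain side.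

Step 5
Reactants: 8 (12R)-13-[3,5-bis(benzyloxy)phenyl]-12-(4,4,5,5-tetramethyl-1,3,2-dioxaborolan-2-yl)tridecan-6-one
Product: 9 (12R)-13-[3,5-bis(benzyloxy)phenyl]-12-hydroxytridecan-6-one
Conditions: 30 % H2O2, 3 M NaOH, THF, 0 °C to rt
Reagents that add atoms: hydrogen peroxide, OO
Why: Alkaline peroxide oxidation of the C–B bond proceeds by 1,2-migration of C2 from boron to oxygen with retention of configuration, so (R)-8 should give (R)-9, and the remote dialkyl ketone should survive at this temperature.

Step 6
Reactants: 9 (12R)-13-[3,5-bis(benzyloxy)phenyl]-12-hydroxytridecan-6-one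
Product: 10 (2R)-1-[3,5-bis(benzyloxy)phenyl]-8-oxotridecan-2-yl acetate
Conditions: Ac2O, pyridine, DMAP (cat.), CH2Cl2, rt
Reagents that add atoms: acetic anhydride, CC(=O)OC(C)=O
Why: DMAP-catalysed acetylation of the only free hydroxyl group; no bond to the stereocentre is broken.

Step 7
Reactants: 10 (2R)-1-[3,5-bis(benzyloxy)phenyl]-8-oxotridecan-2-yl acetate
Product: 11 (2R)-1-(3,5-dihydroxyphenyl)-8-oxotridecan-2-yl acetate
Conditions: H2 (1 atm), 10 % Pd/C, EtOAc, rt
Reagents that add atoms: none
Why: Pd-catalysed hydrogenolysis of the two aryl benzyl ethers under neutral, non-nucleophilic conditions should leave the homobenzylic secondary acetate, the dialkyl ketone and the C2 stereocentre untouched.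

**Compound list**

1 | 5-bromopentanoyl chloride | O=C(Cl)CCCCBr | starting material
2 | n-pentylmagnesium bromide | CCCCC[Mg]Br | starting material
3 | 1-bromodecan-5-one | CCCCCC(=O)CCCCBr | intermediate
4 | 1-iododecan-5-one | CCCCCC(=O)CCCCI | intermediate
5 | 3,5-bis(benzyloxy)benzyl bromide (1,3-bis(benzyloxy)-5-(bromomethyl)benzene) | BrCc1cc(OCc2ccccc2)cc(OCc2ccccc2)c1 | starting material
6 | 2-[3,5-bis(benzyloxy)benzyl]-4,4,5,5-tetramethyl-1,3,2-dioxaborolane | CC1(C)OB(Cc2cc(OCc3ccccc3)cc(OCc3ccccc3)c2)OC1(C)C | intermediate
7 | lithium [3,5-bis(benzyloxy)benzyl](ethenyl)(pinacolato)borate | [Li+].C=C[B-]1(Cc2cc(OCc3ccccc3)cc(OCc3ccccc3)c2)OC(C)(C)C(C)(C)O1 | intermediate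
8 | (12R)-13-[3,5-bis(benzyloxy)phenyl]-12-(4,4,5,5-tetramethyl-1,3,2-dioxaborolan-2-yl)tridecan-6-one | CCCCCC(=O)CCCCC[C@H](Cc1cc(OCc2ccccc2)cc(OCc2ccccc2)c1)B1OC(C)(C)C(C)(C)O1 | intermediate
9 | (12R)-13-[3,5-bis(benzyloxy)phenyl]-12-hydroxytridecan-6-one | CCCCCC(=O)CCCCC[C@H](Cc1cc(OCc2ccccc2)cc(OCc2ccccc2)c1)O | intermediate
10 | (2R)-1-[3,5-bis(benzyloxy)phenyl]-8-oxotridecan-2-yl acetate | CCCCCC(=O)CCCCC[C@H](Cc1cc(OCc2ccccc2)cc(OCc2ccccc2)c1)OC(C)=O | intermediate
11 | (2R)-1-(3,5-dihydroxyphenyl)-8-oxotridecan-2-yl acetate | CCCCCC(=O)CCCCC[C@H](Cc1cc(O)cc(O)c1)OC(C)=O | target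

**Step count and risks**

Total step count: 7. Longest linear sequence: 6 steps (steps 1, 2, 4, 5, 6, 7, from 5-bromopentanoyl chloride).

Steps most likely to fail:

1. Step 4. The enantiofacial selection at the vinyl group may be insufficient with a benzyl migrating group. The ate complex may also be diverted to direct, non-conjunctive transfer of vinyl or benzyl, and the alkylnickel intermediate may undergo β-hydride elimination. Fallback (known chemistry; sets out from 5 and 3, returns at 9): 5 is coupled with vinylmagnesium bromide (CuI cat., THF) to give 1-allyl-3,5-bis(benzyloxy)benzene F1. Epoxidation (mCPBA, CH2Cl2) gives racemic 2-[3,5-bis(benzyloxy)benzyl]oxirane F2. Hydrolytic kinetic resolution with (salen)Co(III)OAc and 0.55 equiv of water then leaves (S)-2-[3,5-bis(benzyloxy)benzyl]oxirane F3; the (S,S)-catalyst is expected to do this, and the other catalyst enantiomer is used if the sense proves opposite. In parallel, 3 is ketalised (ethylene glycol, TsOH, benzene, Dean–Stark) to 2-(4-bromobutyl)-2-pentyl-1,3-dioxolane F4, which with Mg in THF gives [4-(2-pentyl-1,3-dioxolan-2-yl)butyl]magnesium bromide F5. CuI-catalysed opening of F3 by F5 at the terminal epoxide carbon (THF, −30 °C) forms the same C3–C4 bond and should give (2R)-1-[3,5-bis(benzyloxy)phenyl]-7-(2-pentyl-1,3-dioxolan-2-yl)heptan-2-ol F6. Ketal hydrolysis (PPTS, acetone/water) then gives 9.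

2. Step 1. The Grignard reagent may add a second time to the ketone as it forms, or react at the primary C–Br bond. Fallback (sets out from 2, returns at 4): 2 is added to cyclopentanone (THF, 0 °C) to give 1-pentylcyclopentan-1-ol F7. Alkoxy-radical β-scission of its hypoiodite (PhI(OAc)2, I2, CH2Cl2, visible light) should open the five-membered ring with strain release and trap the primary radical as the iodide, giving 4 directly and making 3 unnecessary.

3. Step 3. The benzylboronate formed may undergo Suzuki-type homocoupling with unreacted benzyl bromide, and the benzylic C–B bond may be lost by protodeboronation during purification. Fallback (sets out from 5, returns at 8): 5 is converted with activated Mg (THF, 0 °C, slow addition, high dilution) into 3,5-bis(benzyloxy)benzylmagnesium bromide F8. This is added to commercial vinylboronic acid pinacol ester to form bromomagnesium [3,5-bis(benzyloxy)benzyl](ethenyl)(pinacolato)borate F9. After addition of NaOTf to sequester halide, F9 is coupled with 4 under the nickel conditions of step 4 to give 8, so that no benzylboronate has to be isolated.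

**Further compounds**

F1 | step 4 | 1-allyl-3,5-bis(benzyloxy)benzene | C=CCc1cc(OCc2ccccc2)cc(OCc2ccccc2)c1
F2 | step 4 | rac-2-[3,5-bis(benzyloxy)benzyl]oxirane | C1OC1Cc1cc(OCc2ccccc2)cc(OCc2ccccc2)c1
F3 | step 4 | (S)-2-[3,5-bis(benzyloxy)benzyl]oxirane | C1[C@H](Cc2cc(OCc3ccccc3)cc(OCc3ccccc3)c2)O1
F4 | step 4 | 2-(4-bromobutyl)-2-pentyl-1,3-dioxolane | CCCCCC1(CCCCBr)OCCO1
F5 | step 4 | [4-(2-pentyl-1,3-dioxolan-2-yl)butyl]magnesium bromide | CCCCCC1(CCCC[Mg]Br)OCCO1
F6 | step 4 | (2R)-1-[3,5-bis(benzyloxy)phenyl]-7-(2-pentyl-1,3-dioxolan-2-yl)heptan-2-ol | CCCCCC1(CCCCC[C@H](Cc2cc(OCc3ccccc3)cc(OCc3ccccc3)c2)O)OCCO1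
F7 | step 1 | 1-pentylcyclopentan-1-ol | CCCCCC1(O)CCCC1
F8 | step 3 | 3,5-bis(benzyloxy)benzylmagnesium bromide | Br[Mg]Cc1cc(OCc2ccccc2)cc(OCc2ccccc2)c1
F9 | step 3 | bromomagnesium [3,5-bis(benzyloxy)benzyl](ethenyl)(pinacolato)borate | Br[Mg+].C=C[B-]1(Cc2cc(OCc3ccccc3)cc(OCc3ccccc3)c2)OC(C)(C)C(C)(C)O1
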